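## Retrosynthetic overview
1. Gentiside C (11) ⇒ remove two O-benzyl groups and saturate vinyl to ethyl ⇒ (R)-14-methylhexadec-15-enyl 2,3-bis(benzyloxy)benzoate (9).
2. Key disconnection C13–C14: a branched, enantioselective hydroalkylation of buta-1,3-diene with a primary C13 B-alkyl-9-BBN. Butadiene supplies C14, the 14-CH3, C15 and C16. This is the new reaction; it forms the key C–C bond and sets the only stereocentre.
3. The alkylborane comes from 9-BBN hydroboration of tridec-12-enyl ester 5. Ester 5 comes from tridec-12-en-1-ol and 2,3-bis(benzyloxy)benzoic acid.
4. Tridec-12-en-1-ol comes from undec-10-enylmagnesium bromide and ethylene oxide (C11 + C2).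
5. No ring is constructed. The only ring in the target, the catechol arene, is purchased.

Assumptions: the SMILES is read as (S)-14-methylhexadecyl 2,3-dihydroxybenzoate (13 CH2 between O and the stereocentre, C24H40O4); acid 4 is treated as a catalogue compound (otherwise two routine steps from 2,3-dihydroxybenzoic acid: BnBr/K2CO3, then NaOH); the sense of induction of a new catalytic reaction cannot be predicted, so the ligand antipode that gives (R)-9 is assigned after the first run.

## Route

**Step 1**
Reactants: 1, 11-bromoundec-1-ene; 2, ethylene oxide
Product: 3, tridec-12-en-1-ol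
Conditions: Mg, THF, rt to 40 °C; then CuI (10 mol %), 2 (1.5 equiv, THF solution), −30 to 0 °C; aq NH4Cl
Reagents that add atoms: ethylene oxide (2), C1CO1
Why: Cu-catalysed Grignard opening of an epoxide is a reliable two-carbon homologation, and the remote terminal alkene is inert to the Grignard reagent.

**Step 2**
Reactants: 3, tridec-12-en-1-ol; 4, 2,3-bis(benzyloxy)benzoic acid
Product: 5, tridec-12-en-1-yl 2,3-bis(benzyloxy)benzoate
Conditions: EDC·HCl, DMAP, CH2Cl2, 0 °C to rt
Reagents that add atoms: 2,3-bis(benzyloxy)benzoic acid (4), OC(=O)c1cccc(OCc2ccccc2)c1OCc1ccccc1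
Why: Steglich esterification of an unhindered primary alcohol works well here because benzyl protection removes the acidic, chelating and oxidisable catechol OH groups.

**Step 3**
Reactants: 5, tridec-12-en-1-yl 2,3-bis(benzyloxy)benzoate; 6, 9-borabicyclo[3.3.1]nonane (9-BBN-H)
Product: 7, 13-(9-borabicyclo[3.3.1]nonan-9-yl)tridecyl 2,3-bis(benzyloxy)benzoate (not isolated)
Conditions: 9-BBN-H (0.98 equiv, 0.5 M in THF), 0 °C to rt, 6 h; used directly
Reagents that add atoms: 9-BBN-H (6), [H]B1C2CCCC1CCC2
Why: Brown hydroboration with 9-BBN is >99% anti-Markovnikov on a monosubstituted alkene and leaves benzoate esters and benzyl ethers untouched, and the slight deficit of borane leaves no B–H to consume butadiene in Step 4.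

**Step 4 (key step)**
Reactants: 7, B-alkyl-9-BBN; 8, buta-1,3-diene
Product: 9, (R)-14-methylhexadec-15-en-1-yl 2,3-bis(benzyloxy)benzoate. C14 carries H, CH3, vinyl and the C13 chain.
Conditions: Ni(cod)2 (5 mol %), L*·HCl (6 mol %), NaOt-Bu (6 mol %), 8 (3 equiv, THF solution), MeOH (2 equiv), THF, 25 °C, sealed tube, 16 h; ethanolamine work-up to remove MeO-9-BBN. L* is a very bulky C2-symmetric chiral NHC: an acenaphthoimidazolylidene core bearing 2,6-bis(1-arylethyl)aryl N-wings.
Reagents that add atoms: buta-1,3-diene (8), C=CC=C (MeOH supplies only H)
Why: Proposed new method: a Ni(0)/bulky chiral NHC-catalysed, redox-neutral, branched- and enantioselective hydroalkylation of butadiene with an unstabilised B-alkyl-9-BBN. MeOH, acidified by coordination to the Lewis-acidic boron of 7, protonates L*Ni(0)(η4-butadiene) at a terminal carbon and gives the contact ion pair [L*Ni(η3-syn-1-methylallyl)]+[R–B(OMe)(9-BBN)]−, so one proton transfer creates both the π-crotyl electrophile and the "ate"-activated transmetalating agent; any C–O elimination to methyl butenyl ethers is reversible. The primary alkyl group transfers selectively, as in every B-alkyl Suzuki–Miyaura coupling, to give square-planar L*Ni(η3-crotyl)(CH2R). In that complex the very large NHC must sit beside the unsubstituted allyl terminus, which places the slim primary alkyl cis to the CH(CH3) terminus, so C(sp3)–C(sp3) reductive elimination gives the branched 3-methyl-1-alkene. The η3 form has no cis vacant site for β-H elimination, the ligand bulk blocks binding of a second diene (C8 telomers), and excess butadiene keeps Ni away from the product alkene. The two crotyl faces interconvert quickly by π–σ–π through the CH2 terminus, so C14 is set in the enantio-determining reductive elimination inside the C2-symmetric pocket; the discrimination is CH3 versus H on the allyl terminus, not CH3 versus C2H5, and the ligand antipode is chosen to give R. Closest known reaction types: Ni(0)-catalysed hydroarylation of 1,3-dienes with arylboron reagents in alcohols, Ni-catalysed B-alkyl Suzuki–Miyaura coupling, and Ni-catalysed asymmetric allyl–alkyl coupling with Grignard or zinc reagents. To my knowledge an sp3 organoborane has not been used as the nucleophile in a diene hydrofunctionalisation.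

**Step 5**
Reactants: 9, (R)-14-methylhexadec-15-en-1-yl 2,3-bis(benzyloxy)benzoate
Product: 10, (S)-14-methylhexadecyl 2,3-bis(benzyloxy)benzoate. The spatial arrangement is unchanged; the descriptor changes R to S only because ethyl ranks below the long chain whereas vinyl ranked above it.
Conditions: 2-nitrobenzenesulfonylhydrazide (4 equiv, portionwise), Et3N, CH2Cl2, rt, 12 h
Reagents that add atoms: none
Why: Diimide reduction transfers H2 in a concerted syn fashion and is fastest on monosubstituted alkenes, and because no metal hydride is involved the vinyl group cannot isomerise into the allylic C14–H, so the stereocentre, ester and benzyl ethers all survive.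

**Step 6**
Reactants: 10, (S)-14-methylhexadecyl 2,3-bis(benzyloxy)benzoate
Product: 11, Gentiside C, (S)-14-methylhexadecyl 2,3-dihydroxybenzoate
Conditions: H2 (1 atm), 10% Pd/C, EtOAc/EtOH 1:1, rt; filter through Celite under Ar
Reagents that add atoms: none
Why: Catalytic hydrogenolysis cleaves both aryl benzyl ethers under neutral conditions, the non-benzylic alkyl ester is inert, and the now saturated chain cannot epimerise.

## Compound list
1 | 11-bromoundec-1-ene | C=CCCCCCCCCCBr | starting material
2 | ethylene oxide | C1CO1 | starting material
3 | tridec-12-en-1-ol | C=CCCCCCCCCCCCO | intermediate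
4 | 2,3-bis(benzyloxy)benzoic acid | OC(=O)c1cccc(OCc2ccccc2)c1OCc1ccccc1 | starting material
5 | tridec-12-en-1-yl 2,3-bis(benzyloxy)benzoate | C=CCCCCCCCCCCCOC(=O)c1cccc(OCc2ccccc2)c1OCc1ccccc1 | intermediate
6 | 9-borabicyclo[3.3.1]nonane (9-BBN-H) | [H]B1C2CCCC1CCC2 | starting material
7 | 13-(9-borabicyclo[3.3.1]nonan-9-yl)tridecyl 2,3-bis(benzyloxy)benzoate | O=C(OCCCCCCCCCCCCCB1C2CCCC1CCC2)c1cccc(OCc2ccccc2)c1OCc1ccccc1 | intermediate
8 | buta-1,3-diene | C=CC=C | starting material
9 | (R)-14-methylhexadec-15-en-1-yl 2,3-bis(benzyloxy)benzoate | C=C[C@H](C)CCCCCCCCCCCCCOC(=O)c1cccc(OCc2ccccc2)c1OCc1ccccc1 | intermediate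
10 | (S)-14-methylhexadecyl 2,3-bis(benzyloxy)benzoate | CC[C@H](C)CCCCCCCCCCCCCOC(=O)c1cccc(OCc2ccccc2)c1OCc1ccccc1 | intermediate
11 | Gentiside C, (S)-14-methylhexadecyl 2,3-dihydroxybenzoate | CC[C@H](C)CCCCCCCCCCCCCOC(=O)c1cccc(O)c1O | target

## Summary
Total step count: 6
Longest linear sequence: 6 (1 → 3 → 5 → 7 → 9 → 10 → 11)

Steps most likely to fail:

1. **Step 4 (proposed new reaction).**
   - Failure modes: the linear crotyl regioisomer forms; β-H elimination returns 5 plus butenes; butadiene telomerises; the er is too low.
   - Checking er: take an aliquot of 9 through ozonolysis/NaBH4 and make the Mosher ester of the resulting 2-methyl primary alcohol.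
   - Fallback (known chemistry, chiral pool instead of catalysis): convert commercial (S)-1-bromo-2-methylbutane to its Grignard reagent. Couple it with THP-protected 12-bromododecan-1-ol under Li2CuCl4 catalysis (Kochi-type sp3–sp3 coupling; the β-stereocentre is untouched). Remove the THP group to give (S)-14-methylhexadecan-1-ol, then esterify with 4 to rejoin the route at 10.

2. **Step 5 (saturation next to the stereocentre).**
   - Failure modes: diimide conversion is incomplete and 9 and 10 are hard to separate; any switch to a heterogeneous catalyst risks allylic isomerisation and racemisation.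
   - Fallback: replace direct H2 addition with a two-stage formal hydrogenation. Carry out anti-Markovnikov hydroboration of the vinyl group with catecholborane, then radical-chain protodeboronation (MeOH, 4-tert-butylcatechol, air). The radical is at primary C16, so C14 is never involved.

3. **Step 1 (C13 building block).**
   - Failure modes: Wurtz dimer, bromohydrin by-product, and the handling of ethylene oxide.
   - Fallback: use a C10 + C3 disconnection. Couple allylmagnesium bromide (excess) with 10-bromodecan-1-ol, as its magnesium alkoxide or THP ether, under Li2CuCl4 catalysis. This gives the same tridec-12-en-1-ol (3).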